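**Plan**

- Retrosynthesis: remove the C3 bromine, restore a C2 ester, cut N1–C7a of indole A (the NH indole) to an aryl azidoacrylate, cut its C2=C3 bond to an aryl aldehyde plus azidoacetate, then cut C4–N1' to an ortho-fluorobenzaldehyde and 2,5-dibromoindole (indole B, primed atoms).
- Forward: indole B is made from its oxindole, the anisole is formylated next to fluorine, and the two are joined at C4–N1' by fluoride displacement.
- The pyrrole of indole A closes last (C2=C3 by condensation, N1–C7a by azide thermolysis), followed by ester hydrolysis, decarboxylation and C3 bromination.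
- Enabling feature: C3a lies between C4 (bonded to N1') and C7a, so one formyl carbon on C3a first activates the C4 fluoride and then carries the azidoacrylate that closes onto C7a–H.
- Stereochemistry: the target has no stereocentre; the Z alkene and the azirine stereocentre are transient and the N1'–C4 axis is not controlled.

Key step: step 5

Remark: the N1'–C4 axis has four ortho substituents and is probably configurationally stable, but the target is drawn without an axial descriptor, so it is made as the racemate (compounds 6 and later are racemic about this axis).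

**Step 1**
Reactants: 1 2-bromo-1-fluoro-4-methoxybenzene
Product: 3 3-bromo-2-fluoro-5-methoxybenzaldehyde, via (3-bromo-2-fluoro-5-methoxyphenyl)lithium 2 (not isolated)
Conditions: LiN(iPr)2 (1.1 equiv), THF, −78 °C; DMF, −78 to −20 °C; aq. NH4Cl
Reagents that add atoms: N,N-dimethylformamide, CN(C)C=O
Why: Directed ortho-lithiation followed by DMF formylation, in which fluorine is the strongest ortho-acidifying group and its neighbouring C–H is the least hindered, so the amide base at −78 °C should give aryllithium 2 (kept cold to prevent LiF loss to an aryne), as known for 1-bromo-2-fluoroarenes.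

**Step 2**
Reactants: 4 5-bromoindolin-2-one
Product: 5 2,5-dibromo-1H-indole
Conditions: POBr3 (1.5 equiv), imidazole (1.2 equiv), ClCH2CH2Cl, 80 °C; cold aqueous work-up, product used at once
Reagents that add atoms: phosphorus oxybromide, O=P(Br)(Br)Br
Why: Deoxybromination of a lactam by Vilsmeier-type activation, in which O-phosphorylation of the amide, bromide addition–elimination at C2 and tautomerisation give the aromatic 2-bromoindole, a standard entry to 2-haloindoles from oxindoles, with imidazole buffering the HBr that would degrade the product.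

**Step 3**
Reactants: 3 3-bromo-2-fluoro-5-methoxybenzaldehyde; 5 2,5-dibromo-1H-indole
Product: 6 3-bromo-2-(2,5-dibromo-1H-indol-1-yl)-5-methoxybenzaldehyde
Conditions: Cs2CO3 (2 equiv), DMSO, 80 °C, N2, dark
Reagents that add atoms: none
Why: Nucleophilic aromatic substitution by addition–elimination, in which Cs2CO3 deprotonates the bromine-acidified N–H of 5 and the nitrogen attacks the fluoride-bearing carbon, the ortho formyl group stabilising the Meisenheimer adduct, as in known N-arylations of indoles and carbazoles with ortho-fluorobenzaldehydes.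

**Step 4**
Reactants: 6 3-bromo-2-(2,5-dibromo-1H-indol-1-yl)-5-methoxybenzaldehyde; 7 methyl azidoacetate
Product: 8 methyl (Z)-2-azido-3-[3-bromo-2-(2,5-dibromo-1H-indol-1-yl)-5-methoxyphenyl]prop-2-enoate
Conditions: 7 (4 equiv), NaOMe (4 equiv), MeOH/THF, −15 to 0 °C
Reagents that add atoms: none
Why: Knoevenagel-type aldol condensation (first stage of the Hemetsberger–Knittel synthesis), in which the enolate of 7 adds to the non-enolisable aldehyde and base-promoted dehydration gives the conjugated Z-azidocinnamate, the low temperature keeping the azidoacetate anion from losing N2.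

**Step 5**
Reactants: 8 methyl (Z)-2-azido-3-[3-bromo-2-(2,5-dibromo-1H-indol-1-yl)-5-methoxyphenyl]prop-2-enoate
Product: 10 methyl 5-bromo-4-(2,5-dibromo-1H-indol-1-yl)-7-methoxy-1H-indole-2-carboxylate, via 2H-azirine 9 (not isolated)
Conditions: degassed xylenes (0.03 M), 140 °C
Reagents that add atoms: none
Why: Heating 8 expels N2 to give a vinyl nitrene in equilibrium with 2H-azirine 9; the nitrene nitrogen bonds to the only free ortho carbon of the aryl ring (the future C7a) and a hydrogen shift restores aromaticity, forming N1–C7a and the pyrrole of indole A as its 2-carboxylate. The closest known reaction type is the Hemetsberger–Knittel indole synthesis, which is established for azidocinnamates from 2-substituted 5-methoxybenzaldehydes and gives 4-substituted 7-methoxyindole-2-carboxylates. The one new ring, the five-membered pyrrole, closes by 1,5-electrocyclisation of the conjugated vinyl nitrene onto the arene (formally insertion into the aryl C–H bond) followed by a [1,5]-hydrogen shift. No stereocentre is formed, and the Z geometry of 8 and the stereocentre of 9 vanish in the aromatic product. The step needs regioselectivity between the two ortho carbons and chemoselectivity against indole B: the other ortho carbon carries N1' and cannot rearomatise, and C2' or C7' of indole B could only be reached through seven- or eight-membered transition states, so the five-membered closure should prevail, with dilution suppressing intermolecular nitrene reactions.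

**Step 6**
Reactants: 10 methyl 5-bromo-4-(2,5-dibromo-1H-indol-1-yl)-7-methoxy-1H-indole-2-carboxylate
Product: 11 5-bromo-4-(2,5-dibromo-1H-indol-1-yl)-7-methoxy-1H-indole-2-carboxylic acid
Conditions: LiOH·H2O (5 equiv), THF/MeOH/H2O, 50 °C; 1 M HCl to pH 3
Reagents that add atoms: lithium hydroxide monohydrate, [Li+].[OH-].O
Why: Saponification (BAc2 ester hydrolysis) of an indole-2-carboxylate, in which the aryl bromides and the unactivated C2'–Br bond should be inert to aqueous hydroxide at this temperature.

**Step 7**
Reactants: 11 5-bromo-4-(2,5-dibromo-1H-indol-1-yl)-7-methoxy-1H-indole-2-carboxylic acid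
Product: 12 5-bromo-4-(2,5-dibromo-1H-indol-1-yl)-7-methoxy-1H-indole
Conditions: Ag2CO3 (15 mol%), AcOH (10 mol%), DMSO, 120 °C
Reagents that add atoms: none
Why: Silver-catalysed protodecarboxylation of a heteroaromatic carboxylic acid, in which the silver carboxylate loses CO2 and AcOH protonates the resulting C2–Ag bond, conditions known for indole-2-carboxylic acids and tolerant of aryl bromides.

**Step 8**
Reactants: 12 5-bromo-4-(2,5-dibromo-1H-indol-1-yl)-7-methoxy-1H-indole
Product: 14 3,5-dibromo-4-(2,5-dibromo-1H-indol-1-yl)-7-methoxy-1H-indole, via sodium indol-1-ide 13 (not isolated)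
Conditions: NaH (1.05 equiv), THF, 0 °C; NBS (1.0 equiv), −78 to −20 °C; aq. NH4Cl
Reagents that add atoms: N-bromosuccinimide, O=C1CCC(=O)N1Br
Why: Electrophilic C3 halogenation of a metal indolide (as in hydroxide/halogen 3-halogenations of indoles), in which only indole A has an N–H, so its sodium salt 13 should be far more nucleophilic at C3 than the neutral, N-aryl, doubly brominated indole B and one equivalent of NBS should brominate C3 of ring A through the 3-bromo-3H-indole tautomer.

**Compound list**

1 | 2-bromo-1-fluoro-4-methoxybenzene | COc1ccc(F)c(Br)c1 | starting material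
2 | (3-bromo-2-fluoro-5-methoxyphenyl)lithium | [Li]c1cc(OC)cc(Br)c1F | intermediate
3 | 3-bromo-2-fluoro-5-methoxybenzaldehyde | COc1cc(Br)c(F)c(C=O)c1 | intermediate
4 | 5-bromoindolin-2-one | O=C1Cc2cc(Br)ccc2N1 | starting material
5 | 2,5-dibromo-1H-indole | Brc1cc2cc(Br)ccc2[nH]1 | intermediate
6 | 3-bromo-2-(2,5-dibromo-1H-indol-1-yl)-5-methoxybenzaldehyde | COc1cc(Br)c(-n2c(Br)cc3cc(Br)ccc32)c(C=O)c1 | intermediate
7 | methyl azidoacetate | COC(=O)CN=[N+]=[N-] | starting material
8 | methyl (Z)-2-azido-3-[3-bromo-2-(2,5-dibromo-1H-indol-1-yl)-5-methoxyphenyl]prop-2-enoate | COC(=O)/C(N=[N+]=[N-])=C/c1cc(OC)cc(Br)c1-n1c(Br)cc2cc(Br)ccc21 | intermediate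
9 | methyl 2-[3-bromo-2-(2,5-dibromo-1H-indol-1-yl)-5-methoxyphenyl]-2H-azirine-3-carboxylate (mixture of stereoisomers) | COC(=O)C1=NC1c1cc(OC)cc(Br)c1-n1c(Br)cc2cc(Br)ccc21 | intermediate
10 | methyl 5-bromo-4-(2,5-dibromo-1H-indol-1-yl)-7-methoxy-1H-indole-2-carboxylate | COC(=O)c1cc2c(-n3c(Br)cc4cc(Br)ccc43)c(Br)cc(OC)c2[nH]1 | intermediate
11 | 5-bromo-4-(2,5-dibromo-1H-indol-1-yl)-7-methoxy-1H-indole-2-carboxylic acid | OC(=O)c1cc2c(-n3c(Br)cc4cc(Br)ccc43)c(Br)cc(OC)c2[nH]1 | intermediate
12 | 5-bromo-4-(2,5-dibromo-1H-indol-1-yl)-7-methoxy-1H-indole | COc1cc(Br)c(-n2c(Br)cc3cc(Br)ccc32)c2cc[nH]c12 | intermediate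
13 | sodium 5-bromo-4-(2,5-dibromo-1H-indol-1-yl)-7-methoxyindol-1-ide | [Na+].COc1cc(Br)c(-n2c(Br)cc3cc(Br)ccc32)c2cc[n-]c12 | intermediate
14 | 3,5-dibromo-4-(2,5-dibromo-1H-indol-1-yl)-7-methoxy-1H-indole | COc1cc(Br)c(-n2c(Br)cc3cc(Br)ccc32)c2c(Br)c[nH]c12 | target

**Step count**

Total step count: 8. Longest linear sequence: 7 steps (steps 1, 3, 4, 5, 6, 7, 8); step 2 is a one-step branch.

**Steps most likely to fail**

Step 3. The addition–elimination may stall, because the fluoride carbon has two ortho substituents and is deactivated by the para methoxy group. Prolonged heating with carbonate may also degrade the aldehyde and the 2-bromoindole anion, or divert the ambident anion to C3 arylation. The fallback changes the activating group to a nitrile and sets out from aldehyde 3. One-pot oxime formation and dehydration (NH2OH·HCl, HCO2Na, HCO2H, reflux) should give 3-bromo-2-fluoro-5-methoxybenzonitrile F1. The nitrile is linear and base-stable, so substitution by 5 can be forced (Cs2CO3, DMSO, 110 °C) to 3-bromo-2-(2,5-dibromo-1H-indol-1-yl)-5-methoxybenzonitrile F2. Reduction with iBu2AlH in toluene at −78 °C and acidic hydrolysis of the aldimine comes back to the route at aldehyde 6.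

Step 1. Deprotonation may occur partly or mainly at the C–H flanked by bromine and methoxy, and the lithiated arene may suffer halogen migration or LiF loss. The fallback shields that position and sets out from 1. Demethylation with BBr3 in CH2Cl2 should give 3-bromo-4-fluorophenol F3, and iPr3SiCl with imidazole in DMF should give (3-bromo-4-fluorophenoxy)tri(propan-2-yl)silane F4. The bulky, non-coordinating silyloxy group blocks its neighbouring C–H, so LiN(iPr)2 in THF at −78 °C should give only [3-bromo-2-fluoro-5-(triisopropylsilyloxy)phenyl]lithium F5, which DMF converts to 3-bromo-2-fluoro-5-(triisopropylsilyloxy)benzaldehyde F6. Bu4NF in THF should give 3-bromo-2-fluoro-5-hydroxybenzaldehyde F7, and MeI with K2CO3 in acetone comes back to the route at aldehyde 3.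

Step 8. Bromine may be delivered unselectively, through N-bromination, a second bromination at C2 of ring A, or attack at C3' of indole B. The fallback moves the bromination to the ester stage, where C2 is blocked, and sets out from ester 10. NaH in THF should give the sodium salt of 10, sodium 5-bromo-4-(2,5-dibromo-1H-indol-1-yl)-7-methoxy-2-(methoxycarbonyl)indol-1-ide F8. NBS should brominate its only open nucleophilic carbon to give methyl 3,5-dibromo-4-(2,5-dibromo-1H-indol-1-yl)-7-methoxy-1H-indole-2-carboxylate F9. LiOH·H2O in THF/MeOH/H2O should give 3,5-dibromo-4-(2,5-dibromo-1H-indol-1-yl)-7-methoxy-1H-indole-2-carboxylic acid F10. Protodecarboxylation with Ag2CO3 and AcOH in DMSO, which the ortho bromine should assist, comes back to the route at target 14.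

**Further compounds**

F1 | step 3 | 3-bromo-2-fluoro-5-methoxybenzonitrile | COc1cc(Br)c(F)c(C#N)c1
F2 | step 3 | 3-bromo-2-(2,5-dibromo-1H-indol-1-yl)-5-methoxybenzonitrile | COc1cc(Br)c(-n2c(Br)cc3cc(Br)ccc32)c(C#N)c1
F3 | step 1 | 3-bromo-4-fluorophenol | Oc1ccc(F)c(Br)c1
F4 | step 1 | (3-bromo-4-fluorophenoxy)tri(propan-2-yl)silane | CC(C)[Si](Oc1ccc(F)c(Br)c1)(C(C)C)C(C)C
F5 | step 1 | [3-bromo-2-fluoro-5-(triisopropylsilyloxy)phenyl]lithium | [Li]c1cc(O[Si](C(C)C)(C(C)C)C(C)C)cc(Br)c1F
F6 | step 1 | 3-bromo-2-fluoro-5-(triisopropylsilyloxy)benzaldehyde | O=Cc1cc(O[Si](C(C)C)(C(C)C)C(C)C)cc(Br)c1F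
F7 | step 1 | 3-bromo-2-fluoro-5-hydroxybenzaldehyde | O=Cc1cc(O)cc(Br)c1F
F8 | step 8 | sodium 5-bromo-4-(2,5-dibromo-1H-indol-1-yl)-7-methoxy-2-(methoxycarbonyl)indol-1-ide | [Na+].COC(=O)c1cc2c(-n3c(Br)cc4cc(Br)ccc43)c(Br)cc(OC)c2[n-]1
F9 | step 8 | methyl 3,5-dibromo-4-(2,5-dibromo-1H-indol-1-yl)-7-methoxy-1H-indole-2-carboxylate | COC(=O)c1[nH]c2c(OC)cc(Br)c(-n3c(Br)cc4cc(Br)ccc43)c2c1Br
F10 | step 8 | 3,5-dibromo-4-(2,5-dibromo-1H-indol-1-yl)-7-methoxy-1H-indole-2-carboxylic acid | OC(=O)c1[nH]c2c(OC)cc(Br)c(-n3c(Br)cc4cc(Br)ccc43)c2c1Br
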